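**Retrosynthetic overview**
- Target ⇒ Mizoroki–Heck cut at C12–C13: a 6,7-diacetoxy-8-hydroxy decalin carrying a vinyl group on C9, plus 4-bromofuran-2(5H)-one (the lactone ring is bought in).
- Decalin ⇒ acetonide-protected β-hydroxy aldehyde; both carbocycles come from one acyclic diene–enal–ketone in a single iron-hydride operation that sets C5, C10, C9 and C8.
- Ring order in that operation: ring A first (C5–C10, radical conjugate addition), then ring B (C8–C9, aldol of the enolate so formed).
- Acyclic precursor ⇒ C4–C5 Suzuki union of a D-tartrate-derived alkenyl triflate (brings C6/C7 as a trans-acetonide and the C8 acetyl) with a (Z)-iodo enal (pent-4-enal, Stork–Zhao–Wittig, cross-metathesis with methacrolein).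

Convention: decalin compounds are named with clerodane numbering (ring A C1–C5/C10, ring B C5–C10, C11=C12 on C9, C17 on C8, C18 on C4, C19 on C5, C20 on C9; β = face of C19/C20); the target is (5R,6R,7S,8R,9R,10S,11E).

**Step 1**
Reactants: 1 pent-4-enal
Product: 2 (Z)-6-iodohepta-1,5-diene
Conditions: [Ph3PEt]I, n-BuLi, THF, 0 °C; I2, −78 °C; NaN(SiMe3)2, −20 °C; then 1, −78 °C → rt
Reagents that add atoms: ethyltriphenylphosphonium iodide CC[P+](c1ccccc1)(c1ccccc1)c1ccccc1.[I-]; iodine II
Why: Stork–Zhao–Wittig olefination with the α-iodoethylidene ylide places iodine cis to the chain of an unbranched aldehyde, giving the (Z)-2-iodoalkene that later fixes the cis (ring A) geometry of C3=C4.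

**Step 2**
Reactants: 2 (Z)-6-iodohepta-1,5-diene; 3 2-methylprop-2-enal (methacrolein)
Product: 4 (2E,6Z)-7-iodo-2-methylocta-2,6-dienal
Conditions: 3 (5 equiv), second-generation Hoveyda–Grubbs catalyst (5 mol %), CH2Cl2, 40 °C
Reagents that add atoms: none
Why: Olefin cross-metathesis of the monosubstituted alkene with methacrolein gives the thermodynamically preferred (E)-2-methyl enal, while the trisubstituted vinyl iodide is too hindered to enter the catalytic cycle.

**Step 3**
Reactants: 5 dimethyl (4S,5S)-2,2-dimethyl-1,3-dioxolane-4,5-dicarboxylate (dimethyl 2,3-O-isopropylidene-D-tartrate)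
Product: 7 1,1'-[(4S,5S)-2,2-dimethyl-1,3-dioxolane-4,5-diyl]di(ethan-1-one), via bis-Weinreb amide 6 (not isolated)
Conditions: MeNH(OMe)·HCl, i-PrMgCl, THF, −20 °C; then MeMgBr, −20 → 0 °C; aq. NH4Cl
Reagents that add atoms: methylmagnesium bromide C[Mg]Br
Why: One-pot Weinreb amidation and Grignard addition stops at the ketone through the chelated tetrahedral adduct; the two stereocentres (future C6 and C7) are not touched and the trans arrangement is the stable one.

**Step 4**
Reactants: 7 1,1'-[(4S,5S)-2,2-dimethyl-1,3-dioxolane-4,5-diyl]di(ethan-1-one)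
Product: 9 1-[(4S,5S)-5-acetyl-2,2-dimethyl-1,3-dioxolan-4-yl]ethenyl trifluoromethanesulfonate, via potassium enolate 8 (not isolated)
Conditions: 7 and PhNTf2 in THF, −78 °C; KN(SiMe3)2 (1.0 equiv) added slowly; → 0 °C
Reagents that add atoms: N-phenylbis(trifluoromethanesulfonimide) O=S(=O)(N(c1ccccc1)S(=O)(=O)C(F)(F)F)C(F)(F)F
Why: Kinetic deprotonation of one methyl group (not the hindered α-alkoxy methine) with one equivalent of base and in situ O-triflation gives the mono enol triflate of the C2-symmetric diketone (unreacted 7 is recycled); no stereocentre is affected.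

**Step 5**
Reactants: 9 1-[(4S,5S)-5-acetyl-2,2-dimethyl-1,3-dioxolan-4-yl]ethenyl trifluoromethanesulfonate; 4 (2E,6Z)-7-iodo-2-methylocta-2,6-dienal
Product: 11 (2E,6Z)-8-[(4R,5S)-5-acetyl-2,2-dimethyl-1,3-dioxolan-4-yl]-2,7-dimethylnona-2,6,8-trienal, via alkenylboronate 10 (not isolated)
Conditions: 9, B2pin2, PdCl2(PPh3)2 (3 mol %), PPh3, KOPh, toluene, 50 °C; then 4, PdCl2(dppf) (5 mol %), aq. K3PO4, DMF, 45 °C
Reagents that add atoms: none
Why: Miyaura borylation of the enol triflate followed in the same pot by Suzuki–Miyaura coupling proceeds with retention at both sp2 carbons, giving the 2,3-disubstituted diene with the Z C3=C4 bond; the temperature is kept at or below 50 °C to avoid a 1,5-hydrogen shift in the Z-diene.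

**Step 6**
Reactants: 11 (2E,6Z)-8-[(4R,5S)-5-acetyl-2,2-dimethyl-1,3-dioxolan-4-yl]-2,7-dimethylnona-2,6,8-trienal
Product: 14 (5R,6R,7S,8R,9R,10S)-8-hydroxy-6,7-(isopropylidenedioxy)-12,13,14,15,16-pentanorclerod-3-en-11-al, via tertiary allyl radical 12 (not isolated), via ring A aldehyde enolate 13 (not isolated)
Conditions: Fe(acac)3 (30 mol %), PhSiH3 (2.5 equiv), EtOH/HOCH2CH2OH (5:1), 0.01 M, degassed, 0 °C → rt
Reagents that add atoms: none
Why: Proposed new method: the iron hydride formed from Fe(acac)3 and PhSiH3 transfers a hydrogen atom to the terminal CH2 (C19) of the diene, the tertiary allyl radical 12 closes ring A by 6-exo conjugate addition to the enal (C5–C10) through a half-chair with the enal arm and the dioxolanyl group pseudo-equatorial (C19 axial) and with C10 arriving anti to the C6–O bond while H6 lies in the diene plane (A1,3 strain to C18), divalent iron reduces the α-formyl radical to enolate 13, and 13 adds to the C8 ketone (ring B) on the face fixed by A1,3 strain (H10 in the enolate plane, so C20 becomes axial and CHO equatorial) in a chair that keeps O6/O7 diequatorial and the C8 methyl equatorial; the closest known reaction type is the hydrogen-atom-transfer-initiated radical conjugate addition–aldol (radical–polar crossover) polycyclisation of 1,1-disubstituted alkene/enal/ketone substrates, and what is new is a conjugated diene as the hydrogen acceptor.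

**Step 7**
Reactants: 14 (5R,6R,7S,8R,9R,10S)-8-hydroxy-6,7-(isopropylidenedioxy)-12,13,14,15,16-pentanorclerod-3-en-11-al
Product: 15 (5R,6R,7S,8R,9R,10S)-6,7-(isopropylidenedioxy)-13,14,15,16-tetranorcleroda-3,11-dien-8-ol
Conditions: CH2I2, Zn, Ti(Oi-Pr)4, THF, 0 °C → rt
Reagents that add atoms: diiodomethane ICI
Why: Takai-type methylenation with the geminal dizinc reagent converts the hindered α-quaternary aldehyde to the vinyl group without base, so the β-hydroxy aldehyde cannot undergo retro-aldol; no stereocentre is changed.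

**Step 8**
Reactants: 15 (5R,6R,7S,8R,9R,10S)-6,7-(isopropylidenedioxy)-13,14,15,16-tetranorcleroda-3,11-dien-8-ol
Product: 16 (5R,6R,7S,8R,9R,10S)-13,14,15,16-tetranorcleroda-3,11-diene-6,7,8-triol
Conditions: AcOH/H2O (4:1), 45 °C
Reagents that add atoms: none
Why: Acid-catalysed acetal hydrolysis removes the strained trans-fused isopropylidene group under conditions too mild to ionise the tertiary C8 alcohol or protonate the alkenes.

**Step 9**
Reactants: 16 (5R,6R,7S,8R,9R,10S)-13,14,15,16-tetranorcleroda-3,11-diene-6,7,8-triol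
Product: 17 (5R,6R,7S,8R,9R,10S)-8-hydroxy-13,14,15,16-tetranorcleroda-3,11-diene-6,7-diyl diacetate
Conditions: Ac2O, pyridine, DMAP (cat.), CH2Cl2, rt
Reagents that add atoms: acetic anhydride CC(=O)OC(C)=O
Why: DMAP-catalysed acylation esterifies the two secondary hydroxyls while the tertiary C8 hydroxyl, flanked by the C9 quaternary carbon, does not react at room temperature.

**Step 10**
Reactants: 17 (5R,6R,7S,8R,9R,10S)-8-hydroxy-13,14,15,16-tetranorcleroda-3,11-diene-6,7-diyl diacetate; 18 4-bromofuran-2(5H)-one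
Product: 19 (5R,6R,7S,8R,9R,10S,11E)-6,7-diacetoxy-8-hydroxycleroda-3,11,13-trien-15,16-olide (CNP0383656.1)
Conditions: Pd(OAc)2 (10 mol %), n-Bu4NCl, NaHCO3, DMF, 70 °C
Reagents that add atoms: none
Why: Mizoroki–Heck reaction: the alkenylpalladium from 18 inserts at the terminal carbon of the monosubstituted alkene and syn β-hydride elimination gives only the (E)-diene, because C9 is quaternary and offers no second β-hydrogen.

**Compound list**
1 | pent-4-enal | C=CCCC=O | starting material
2 | (Z)-6-iodohepta-1,5-diene | C=CCC/C=C(\I)C | intermediate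
3 | 2-methylprop-2-enal (methacrolein) | CC(=C)C=O | starting material
4 | (2E,6Z)-7-iodo-2-methylocta-2,6-dienal | C/C(I)=C/CC/C=C(\C)C=O | intermediate
5 | dimethyl (4S,5S)-2,2-dimethyl-1,3-dioxolane-4,5-dicarboxylate (dimethyl 2,3-O-isopropylidene-D-tartrate) | COC(=O)[C@H]1OC(C)(C)O[C@@H]1C(=O)OC | starting material
6 | (4S,5S)-N4,N5-dimethoxy-N4,N5,2,2-tetramethyl-1,3-dioxolane-4,5-dicarboxamide (bis-Weinreb amide, not isolated) | CON(C)C(=O)[C@H]1OC(C)(C)O[C@@H]1C(=O)N(C)OC | intermediate
7 | 1,1'-[(4S,5S)-2,2-dimethyl-1,3-dioxolane-4,5-diyl]di(ethan-1-one) | CC(=O)[C@H]1OC(C)(C)O[C@@H]1C(C)=O | intermediate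
8 | potassium 1-[(4S,5S)-5-acetyl-2,2-dimethyl-1,3-dioxolan-4-yl]ethen-1-olate (not isolated) | CC(=O)[C@H]1OC(C)(C)O[C@@H]1C(=C)[O-].[K+] | intermediate
9 | 1-[(4S,5S)-5-acetyl-2,2-dimethyl-1,3-dioxolan-4-yl]ethenyl trifluoromethanesulfonate | CC(=O)[C@H]1OC(C)(C)O[C@@H]1C(=C)OS(=O)(=O)C(F)(F)F | intermediate
10 | 1-[(4S,5R)-2,2-dimethyl-5-[1-(4,4,5,5-tetramethyl-1,3,2-dioxaborolan-2-yl)ethenyl]-1,3-dioxolan-4-yl]ethan-1-one (not isolated) | CC(=O)[C@H]1OC(C)(C)O[C@@H]1C(=C)B1OC(C)(C)C(C)(C)O1 | intermediate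
11 | (2E,6Z)-8-[(4R,5S)-5-acetyl-2,2-dimethyl-1,3-dioxolan-4-yl]-2,7-dimethylnona-2,6,8-trienal | CC(=O)[C@H]1OC(C)(C)O[C@@H]1C(=C)/C(C)=C\CC/C=C(\C)C=O | intermediate
12 | (2E,6Z)-8-[(4R,5S)-5-acetyl-2,2-dimethyl-1,3-dioxolan-4-yl]-2,7-dimethyl-1-oxonona-2,6-dien-8-yl, the tertiary allyl radical (not isolated) | CC(=O)[C@H]1OC(C)(C)O[C@@H]1[C](C)/C(C)=C\CC/C=C(\C)C=O | intermediate
13 | 2-[(1R,2R)-2-[(4R,5S)-5-acetyl-2,2-dimethyl-1,3-dioxolan-4-yl]-2,3-dimethylcyclohex-3-en-1-yl]prop-1-en-1-olate, iron-bound ring A enolate (not isolated) | CC(=O)[C@H]1OC(C)(C)O[C@@H]1[C@@]2(C)C(C)=CCC[C@@H]2C(C)=C[O-] | intermediate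
14 | (5R,6R,7S,8R,9R,10S)-8-hydroxy-6,7-(isopropylidenedioxy)-12,13,14,15,16-pentanorclerod-3-en-11-al (trans-decalin; 6β,7α-acetonide, 8α-OH, 9α-CHO, 10α-H) | CC1(C)O[C@H]2[C@H](O1)[C@](C)(O)[C@](C)(C=O)[C@H]3CCC=C(C)[C@]23C | intermediate
15 | (5R,6R,7S,8R,9R,10S)-6,7-(isopropylidenedioxy)-13,14,15,16-tetranorcleroda-3,11-dien-8-ol | CC1(C)O[C@H]2[C@H](O1)[C@](C)(O)[C@](C)(C=C)[C@H]3CCC=C(C)[C@]23C | intermediate
16 | (5R,6R,7S,8R,9R,10S)-13,14,15,16-tetranorcleroda-3,11-diene-6,7,8-triol | O[C@H]1[C@H](O)[C@](C)(O)[C@](C)(C=C)[C@H]2CCC=C(C)[C@]12C | intermediate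
17 | (5R,6R,7S,8R,9R,10S)-8-hydroxy-13,14,15,16-tetranorcleroda-3,11-diene-6,7-diyl diacetate | CC(=O)O[C@H]1[C@H](OC(C)=O)[C@](C)(O)[C@](C)(C=C)[C@H]2CCC=C(C)[C@]12C | intermediate
18 | 4-bromofuran-2(5H)-one | O=C1C=C(Br)CO1 | starting material
19 | (5R,6R,7S,8R,9R,10S,11E)-6,7-diacetoxy-8-hydroxycleroda-3,11,13-trien-15,16-olide (CNP0383656.1) | CC(=O)O[C@H]1[C@H](OC(C)=O)[C@](C)(O)[C@](C)(/C=C/C2=CC(=O)OC2)[C@H]2CCC=C(C)[C@]12C | target

**Step count and risks**

Total steps: 10. Longest linear sequence: 8 (5 → 7 → 9 → 11 → 14 → 15 → 16 → 17 → 19; the arm 1 → 2 → 4 → 11 joins at step 5 and is equally long).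

Step 6 is the step most likely to fail. The stabilised allyl radical may be reduced before it closes ring A. The C5/C10 sense rests on conformational models (allylic strain, attack anti to the C6–O bond) and not on a direct precedent. The C8 epimer ratio in the aldol is expected to be modest. One safeguard is built in: a trans-fused 5,10-isomer of the wrong facial sense cannot close ring B, because its acetonide oxygens would be trans-diaxial. The fallback sets out from 11 and returns at 14 by separating the two ring closures. Compound 11 is cyclised under purely reductive hydrogen-atom-transfer conditions (Mn(dpm)3, PhSiH3, i-PrOH, rt), where the α-formyl radical is simply reduced, to give the ring A keto aldehyde F1 as C9 epimers. Ring B is then closed in a separate, reversible enamine aldol (pyrrolidine, AcOH, CH2Cl2, rt). Both C9 epimers converge through the common enamine, and the chair with O6/O7 and C17 equatorial leads to 14.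

Step 5 is the second risk. The coupling joins two hindered alkenyl partners next to a base-sensitive enal and an α-alkoxy ketone, and the boronate can protodeboronate. The fallback sets out from 9 and returns at 11 without base. Triflate 9 is stannylated ((Bu3Sn)2, Pd(PPh3)4, LiCl, THF, 60 °C) to the alkenylstannane F2. F2 is then joined to 4 by copper-assisted Stille coupling (Pd2(dba)3, AsPh3, CuI, DMF, rt).

Step 10 is the third risk. The vinyl group sits on a quaternary carbon next to a tertiary alcohol, and the bromobutenolide is sensitive to base and heat. The fallback sets out from 14 and returns at 19 with the C11=C12 bond made by olefination instead. Takai iodo-olefination of 14 (CrCl2, CHI3, THF, 0 °C) gives the (E)-vinyl iodide F3. Stille coupling with 4-(tributylstannyl)furan-2(5H)-one (Pd2(dba)3, AsPh3, CuI, DMF, rt) gives the butenolide acetonide F4. AcOH/H2O gives the butenolide triol F5, and Ac2O, pyridine, DMAP gives 19.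

**Further compounds**
F1 | step 6 | (2RS)-2-[(1R,2R)-2-[(4R,5S)-5-acetyl-2,2-dimethyl-1,3-dioxolan-4-yl]-2,3-dimethylcyclohex-3-en-1-yl]propanal | CC(=O)[C@H]1OC(C)(C)O[C@@H]1[C@@]2(C)C(C)=CCC[C@@H]2C(C)C=O
F2 | step 5 | 1-[(4S,5S)-2,2-dimethyl-5-[1-(tributylstannyl)ethenyl]-1,3-dioxolan-4-yl]ethan-1-one | CC(=O)[C@H]1OC(C)(C)O[C@@H]1C(=C)[Sn](CCCC)(CCCC)CCCC
F3 | step 10 | (5R,6R,7S,8R,9S,10S,11E)-12-iodo-6,7-(isopropylidenedioxy)-13,14,15,16-tetranorcleroda-3,11-dien-8-ol | CC1(C)O[C@H]2[C@H](O1)[C@](C)(O)[C@](C)(/C=C/I)[C@H]3CCC=C(C)[C@]23C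
F4 | step 10 | (5R,6R,7S,8R,9R,10S,11E)-8-hydroxy-6,7-(isopropylidenedioxy)cleroda-3,11,13-trien-15,16-olide | CC1(C)O[C@H]2[C@H](O1)[C@](C)(O)[C@](C)(/C=C/C4=CC(=O)OC4)[C@H]3CCC=C(C)[C@]23C
F5 | step 10 | (5R,6R,7S,8R,9R,10S,11E)-6,7,8-trihydroxycleroda-3,11,13-trien-15,16-olide | O[C@H]1[C@H](O)[C@](C)(O)[C@](C)(/C=C/C2=CC(=O)OC2)[C@H]2CCC=C(C)[C@]12C
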